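## Analysis of the target

The target 18 is (R)-7-bromo-6-hydroxy-2-(4-hydroxy-4-methylpentyl)-2-methylchroman-4-one. Ring A is a benzene ring with a free hydroxyl at C6 and bromine at C7. Ring B is the dihydropyranone formed by O1, C2, C3, C4 (ketone), C4a and C8a. The only stereocentre is C2 (R), a fully substituted ether carbon bearing a methyl group and the chain C1'–C4', whose terminus C4' is a tertiary carbinol with two methyl groups. No second centre exists to relay from, so the configuration must be set absolutely.

The sensitive groups are:
- the β-aryloxy ketone: enolisation towards C3 can expel the O1 phenoxide and reclose without memory, which would racemise C2;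
- the tertiary alcohol, which ionises under strong acid;
- the aryl bromide, which excludes hydrogenolysis, lithium reagents and long contact with zerovalent palladium;
- the 6-hydroxyl para to O1, an easily oxidised hydroquinone monoether.

The difficulty is that O1–C2 joins oxygen to a tertiary carbon and cannot be made by displacement. The feature used here is that C2 carries one methyl and one methylene (C1'). C2 and C1' are thus the two carbons of a 1,1-disubstituted alkene placed six atoms from the phenol oxygen O1. Addition of O1 to the internal carbon leaves a metal on C1' with no hydrogen on the neighbouring carbon, free to form C1'–C2'.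

## Retrosynthetic reasoning

**18 back to 15 (no skeletal bond cut).** The C6 hydroxyl is traced back to the methoxymethyl ether 17, the C4 ketone to the benzylic alcohol 16, and that alcohol to its silyl ether 15. The ketone is introduced late for three reasons. A C4 carbonyl would compete with the side-chain ketone for the methyl nucleophile. It would open the base-mediated racemisation channel at C2 early. And in the cyclisation substrate it would pull the alkene into conjugation. The phenol stays masked until the end because the oxidant for C4 would attack a free hydroquinone monoether.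

**15 back to 13 (C4'–CH3 and the C2'=C3' unsaturation).** One methyl on C4' is cut, leading to methyl ketone 14, and the C2'–C3' single bond is traced back to the E-enone 13. This leaves a chain that an alkene partner can deliver in one piece. The forward steps are a conjugate hydride delivery from copper that spares the aryl bromide, and addition of a methylmagnesium halide to the only carbonyl present.

**13 back to 10 and 11 (O1–C2 and C1'–C2').** This is the key disconnection. Both bonds are cut in one operation, giving phenol 10, which carries a 1,1-disubstituted alkene, and the four-carbon enone 11. The cut is made here because it is the only one that forms the tertiary ether bond and the stereocentre together from an achiral alkene carbon. The forward reaction must add O1 to one face of the alkene under control of a chiral divalent palladium catalyst and trap the resulting alkylpalladium 12 with 11 before anything else happens. The absence of hydrogen on C2 is what makes 12 persistent enough for this. The C4 oxygen is carried as a silyl ether on an sp3 carbon, a passenger stereocentre that is erased later.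

**10 back to 8 (protecting-group change only).** Phenol 10 comes from the bis-silyl ether 9 by selective loss of the aryl silyl group, and 9 from carbinol 8 by silylation. The phenol has to be masked during the preceding C–C bond formation and the benzylic oxygen has to be masked during the palladium step. One silyl type on both oxygens, differentiated by the leaving-group ability of phenoxide, does both jobs.

**8 back to 4 and 5 (C3–C4, chroman numbering).** The bond between the carbinol carbon and its neighbouring methylene is cut, giving aryl aldehyde 4 and the 2-methylallyl nucleophile 5. A chiral allylborane 6, made in the flask from 5, should add to one face of the aldehyde. C4 is then a single enantiomer, so the palladium step gives one diastereomer series and any C2 epimer becomes a separable diastereomer.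

**4 back to 1 (oxygen substituents only).** Aldehyde 4 is traced through the mono-acetal 3 and the dihydroxy aldehyde 2 to the commercial dimethoxy aldehyde 1. Compound 1 already has bromine, both oxygens and the formyl carbon in the required positions, so no aromatic substitution with a regiochemical question is needed.

## Alternatives that were turned down

**Alternative 1:** The disconnection is the aryl–oxygen bond O1–C8a, with C2 and its oxygen, methyl and chain taken ready-made from (R)-linalool (A3). The vinyl group of A3 would be converted into the CH2–C(=O)–aryl unit of the β-hydroxy ketone A2, (R)-1-[5-(benzyloxy)-2-fluorophenyl]-3-hydroxy-3,7-dimethyloct-6-en-1-one. In the key step the potassium alkoxide of A2 displaces the fluoride activated by the ortho ketone and closes ring B to A1, (R)-6-(benzyloxy)-2-methyl-2-(4-methylpent-3-enyl)chroman-4-one.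

- For: the stereocentre is bought, no bond at C2 is made or broken in the ring closure, and the displacement is operationally simple. On the source of chirality this alternative is stronger than the chosen plan, which must create the centre with a catalyst.
- Against: the attacking alkoxide is a tertiary aldolate. Retro-aldol cleavage into an aryl methyl ketone enolate and a methyl ketone is fast for this type, and recombination would return A2 as a racemate. Elimination of water also competes.
- Against: A1 is far from the target. C7 has no bromine, the chain ends in a trisubstituted alkene, and the phenol is benzylated. Bromination would have to choose C7 over C5 and C8 on a ring whose directing effects are not decisive. The alkene must be hydrated first, and the benzyl ether must be removed before bromine arrives because hydrogenolysis and an aryl bromide do not coexist.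
- Comparison: the chosen plan buys ring A with bromine and both oxygens in place, forms C2 in a step with no reverse channel, and delivers the chain at the right oxidation pattern in the same operation.

**Alternative 2:** The disconnection is the C3=C4 bond of a 4-silyloxy-2H-chromene, the silyl enol ether of the target ketone. The diene A5 is an aryl silyl enol ether whose ortho oxygen carries the (R)-configured tertiary allylic carbon. The second-generation Grubbs catalyst closes it, with loss of a two-carbon alkene, to A4, (R)-7-bromo-4,6-bis(tert-butyldimethylsilyloxy)-2-methyl-2-[4-methyl-4-(tert-butyldimethylsilyloxy)pentyl]-2H-chromene.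

- For: the metathesis does not touch the stereocentre, and A4 is the fully silylated target, so one deprotection could end the synthesis. On endgame length this is stronger than the chosen route, which needs five steps after its key step.
- Against: the ring closure is the easy part and the burden moves to A5. Its O1–C2 bond is a hindered tertiary allylic aryl ether that must be made as a single enantiomer next to an ortho acyl group. An alkoxide strong enough for aromatic substitution would first deprotonate the aryl methyl ketone. A tertiary allyl aryl ether with a free ortho position (C8) is also prone to Claisen rearrangement or ionisation on warming.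
- Against: the closure joins a vinyl group on a quaternary carbon to an electron-rich 1,1-disubstituted enol ether, both slow partners. The tertiary silyl ether would need forcing fluoride or acid, which threatens C2 or the carbinol.
- Comparison: the chosen strategy makes the very bond that this alternative presupposes, together with the stereocentre, in one catalytic step from a simple phenol. It pays for this with the longer endgame.

**Alternative 3:** The disconnection is C2–C3. The aryl diazomethyl ketone A7 is decomposed by Rh2(OAc)4. The carbene carbon, the future C3, inserts into the methine C–H bond of the (R)-configured secondary alkyl aryl ether and closes ring B to A6, (R)-7-bromo-6-(tert-butyldimethylsilyloxy)-2-methyl-2-[4-methyl-4-(triethylsilyloxy)pentyl]chroman-4-one.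

- For: carbene C–H insertion proceeds with retention, so the quaternary centre derives from an easily made secondary carbinol centre. The C–H bond is activated by the adjacent oxygen, and A6 needs only desilylation. On step count after the key step and on simplicity of the chirality source this alternative is as strong as or stronger than the chosen one.
- Against: the ether oxygen lies five atoms from the carbene. Attack on that oxygen gives a five-membered oxonium ylide whose 1,2-shift leads to a 2,2-disubstituted benzofuranone. This competes with the six-membered insertion and gains when the C–H bond is a hindered methine. Insertion into the neighbouring chain methylene is a further competitor.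
- Against: the diazoketone requires a diazoalkane reagent on an acid chloride, and the benzoic acid needed has the same four-substituent pattern that must be assembled anyway.
- Comparison: the chosen key step is precedented on the same substrate class for the same six-membered closure, offers the oxygen only one carbon to attack, and forms C1'–C2' in the same operation. It is longer after the key step.

Key step: step 7

Assumption: the (S,S)-enantiomer of the benzyl-substituted BOXAX ligand is taken to deliver O1 to the alkene face that gives 2R, by analogy with 2-methyl-2-alkenylchromans of the same spatial arrangement at C2; the antipodal ligand is the remedy if the sense is the reverse.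

## Route

Step 1
Reactants: 1 4-bromo-2,5-dimethoxybenzaldehyde
Product: 2 4-bromo-2,5-dihydroxybenzaldehyde
Conditions: BBr3 (3 equiv), CH2Cl2, −78 °C → rt; H2O
Reagents that add atoms: none
Why: Lewis-acid ether cleavage (BBr3 demethylation) removes both aryl methyl ethers while the formyl group and the aryl bromide are inert; it is done first, before any acid-sensitive group is present.

Step 2
Reactants: 2 4-bromo-2,5-dihydroxybenzaldehyde
Product: 3 4-bromo-2-hydroxy-5-(methoxymethoxy)benzaldehyde
Conditions: MOMCl (1.05 equiv), i-Pr2NEt (1.2 equiv), CH2Cl2, 0 °C
Reagents that add atoms: chloromethyl methyl ether, COCCl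
Why: Selective O-alkylation of a phenol: the 2-OH is locked in a hydrogen bond to the formyl oxygen and is the poorer nucleophile, so one equivalent of the chloride should go to the 5-OH. The methoxymethyl ether is chosen because it survives base, fluoride, organomagnesium reagents and oxidants and can be removed last without touching the bromide.

Step 3
Reactants: 3 4-bromo-2-hydroxy-5-(methoxymethoxy)benzaldehyde
Product: 4 4-bromo-2-(tert-butyldimethylsilyloxy)-5-(methoxymethoxy)benzaldehyde
Conditions: TBSCl (1.2 equiv), imidazole (2 equiv), DMF, rt
Reagents that add atoms: tert-butyldimethylsilyl chloride, CC(C)(C)[Si](C)(C)Cl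
Why: Imidazole-promoted silylation of the remaining phenol. A free hydroxyl would protonate the allylborane of step 4 and tie boron to the carbonyl, and an aryl silyl ether can later be removed beside an alkyl silyl ether.

Step 4
Reactants: 4 4-bromo-2-(tert-butyldimethylsilyloxy)-5-(methoxymethoxy)benzaldehyde; 5 (2-methylallyl)magnesium chloride
Product: 8 (S)-1-[4-bromo-2-(tert-butyldimethylsilyloxy)-5-(methoxymethoxy)phenyl]-3-methylbut-3-en-1-ol, via B-(2-methylallyl)diisopinocampheylborane 6 (not isolated), via homoallylic diisopinocampheylborinate 7 (not isolated)
Conditions: 5 (1.3 equiv), (−)-Ipc2BOMe (1.4 equiv), Et2O, −78 °C → rt; then 4, −78 °C; then pH 7 phosphate buffer, MeOH, 30% H2O2, 0 °C → rt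
Reagents that add atoms: none
Why: Brown asymmetric allylboration: transmetallation gives borane 6, which adds to the aldehyde through a closed chair transition state to give borinate 7, and neutral oxidative work-up releases 8. The isopinocampheyl groups derived from (+)-α-pinene should direct the 2-methylallyl group to the Si face of the aryl aldehyde, which corresponds to the S carbinol.

Step 5
Reactants: 8 (S)-1-[4-bromo-2-(tert-butyldimethylsilyloxy)-5-(methoxymethoxy)phenyl]-3-methylbut-3-en-1-ol
Product: 9 (S)-tert-butyl-[1-[4-bromo-2-(tert-butyldimethylsilyloxy)-5-(methoxymethoxy)phenyl]-3-methylbut-3-enyloxy]dimethylsilane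
Conditions: TBSOTf (1.3 equiv), 2,6-lutidine (2 equiv), CH2Cl2, −78 → 0 °C
Reagents that add atoms: tert-butyldimethylsilyl trifluoromethanesulfonate, CC(C)(C)[Si](C)(C)OS(=O)(=O)C(F)(F)F
Why: Silylation of a hindered secondary benzylic alcohol with a silyl triflate and a hindered pyridine base; the acetal and the 1,1-disubstituted alkene should be untouched at this temperature. Any aryl-to-alkyl silyl transfer during step 4 is harmless, because steps 5 and 6 converge on 10.

Step 6
Reactants: 9 (S)-tert-butyl-[1-[4-bromo-2-(tert-butyldimethylsilyloxy)-5-(methoxymethoxy)phenyl]-3-methylbut-3-enyloxy]dimethylsilane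
Product: 10 (S)-5-bromo-2-[1-(tert-butyldimethylsilyloxy)-3-methylbut-3-enyl]-4-(methoxymethoxy)phenol
Conditions: K2CO3 (1 equiv), MeOH, 0 °C → rt; aq. NH4Cl
Reagents that add atoms: none
Why: Base-mediated methanolysis of an aryl silyl ether: phenoxide leaves silicon far more readily than a secondary alkoxide, so the benzylic silyl ether should remain. The stereocentre is not involved.

Step 7
Reactants: 10 (S)-5-bromo-2-[1-(tert-butyldimethylsilyloxy)-3-methylbut-3-enyl]-4-(methoxymethoxy)phenol; 11 but-3-en-2-one
Product: 13 (E)-5-[(2R,4S)-7-bromo-4-(tert-butyldimethylsilyloxy)-6-(methoxymethoxy)-2-methylchroman-2-yl]pent-3-en-2-one, via chromanylmethylpalladium trifluoroacetate 12 (not isolated)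
Conditions: Pd(OCOCF3)2 (10 mol %), (S,S)-Bn-BOXAX [(S)-2,2'-bis[(4S)-4-benzyl-4,5-dihydrooxazol-2-yl]-1,1'-binaphthyl] (40 mol %), p-benzoquinone (4 equiv), 11 (5 equiv), CH2Cl2, rt
Reagents that add atoms: none
Why: Divalent palladium held by the C2-symmetric bis(oxazoline) coordinates the 1,1-disubstituted alkene of 10, and the phenol oxygen adds to the internal carbon in a 6-exo-trig oxypalladation that forms O1–C2, closes ring B and gives alkylpalladium 12. Because C2 carries no hydrogen, 12 cannot undergo β-hydride elimination; it inserts the terminal carbon of 11 (C1'–C2'), syn β-hydride elimination then releases the E-enone 13, and p-benzoquinone returns the zerovalent palladium to the divalent state. The closest known reaction type is the enantioselective domino Wacker–Heck reaction of 2-(3-methylbut-3-enyl)phenols, including para-alkoxy phenols, with acrylates and vinyl ketones under this catalyst system; the present substrate differs by the benzylic silyloxy group and the aryl bromide. The new stereocentre C2 is controlled by the ligand through the choice of alkene face in the oxypalladation, while C4 is carried unchanged. The step needs facial selectivity, 6-exo closure, capture by the enone and survival of the C–Br bond. Attack at the more substituted alkene carbon secures the ring size. The phosphine-free conditions at room temperature, where benzoquinone should intercept zerovalent palladium before it inserts into C–Br, protect the bromide. Since C4 is a single enantiomer, a C2 epimer would be a diastereomer and removable by chromatography.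

Step 8
Reactants: 13 (E)-5-[(2R,4S)-7-bromo-4-(tert-butyldimethylsilyloxy)-6-(methoxymethoxy)-2-methylchroman-2-yl]pent-3-en-2-one
Product: 14 5-[(2R,4S)-7-bromo-4-(tert-butyldimethylsilyloxy)-6-(methoxymethoxy)-2-methylchroman-2-yl]pentan-2-one
Conditions: [(Ph3P)CuH]6 (0.4 equiv), H2O (3 equiv), degassed toluene, rt
Reagents that add atoms: none
Why: Stryker conjugate reduction: hydride is delivered to C2' of the enone and the copper enolate is protonated by water. The aryl bromide, which would be at risk under hydrogen over palladium, and both protecting groups should be left alone.

Step 9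
Reactants: 14 5-[(2R,4S)-7-bromo-4-(tert-butyldimethylsilyloxy)-6-(methoxymethoxy)-2-methylchroman-2-yl]pentan-2-one
Product: 15 5-[(2R,4S)-7-bromo-4-(tert-butyldimethylsilyloxy)-6-(methoxymethoxy)-2-methylchroman-2-yl]-2-methylpentan-2-ol
Conditions: MeMgBr (1.5 equiv), THF, −78 → 0 °C; aq. NH4Cl
Reagents that add atoms: methylmagnesium bromide, C[Mg]Br
Why: Grignard 1,2-addition to the methyl ketone creates the tertiary carbinol C4'. C4 is still a silyl ether, so only one carbonyl is present, and MeMgBr does not exchange with the aryl bromide at this temperature.

Step 10
Reactants: 15 5-[(2R,4S)-7-bromo-4-(tert-butyldimethylsilyloxy)-6-(methoxymethoxy)-2-methylchroman-2-yl]-2-methylpentan-2-ol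
Product: 16 (2R,4S)-7-bromo-2-(4-hydroxy-4-methylpentyl)-6-(methoxymethoxy)-2-methylchroman-4-ol
Conditions: Bu4NF (1.5 equiv), THF, 0 °C → rt
Reagents that add atoms: none
Why: Fluoride cleavage of the Si–O bond; acetal, bromide and tertiary alcohol are inert. There is not yet a C4 ketone that basic fluoride could enolise.

Step 11
Reactants: 16 (2R,4S)-7-bromo-2-(4-hydroxy-4-methylpentyl)-6-(methoxymethoxy)-2-methylchroman-4-ol
Product: 17 (R)-7-bromo-2-(4-hydroxy-4-methylpentyl)-6-(methoxymethoxy)-2-methylchroman-4-one
Conditions: Dess–Martin periodinane (1.3 equiv), CH2Cl2, 0 °C → rt
Reagents that add atoms: none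
Why: Dess–Martin oxidation of the secondary benzylic alcohol under near-neutral conditions; the tertiary alcohol cannot be oxidised and the phenol is still masked. The passenger centre C4 disappears, and C2 is untouched because no base is present.

Step 12
Reactants: 17 (R)-7-bromo-2-(4-hydroxy-4-methylpentyl)-6-(methoxymethoxy)-2-methylchroman-4-one
Product: 18 (R)-7-bromo-6-hydroxy-2-(4-hydroxy-4-methylpentyl)-2-methylchroman-4-one
Conditions: 2 M aq. HCl, THF, rt → 40 °C
Reagents that add atoms: none
Why: Acid-catalysed hydrolysis of the aryl methoxymethyl acetal, the most acid-labile group present. Dilute aqueous acid at this temperature should neither ionise the tertiary alcohol nor open ring B at a meaningful rate.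

## Compound list

1 | 4-bromo-2,5-dimethoxybenzaldehyde | COc1cc(C=O)c(OC)cc1Br | starting material
2 | 4-bromo-2,5-dihydroxybenzaldehyde | O=Cc1cc(O)c(Br)cc1O | intermediate
3 | 4-bromo-2-hydroxy-5-(methoxymethoxy)benzaldehyde | O=Cc1cc(OCOC)c(Br)cc1O | intermediate
4 | 4-bromo-2-(tert-butyldimethylsilyloxy)-5-(methoxymethoxy)benzaldehyde | O=Cc1cc(OCOC)c(Br)cc1O[Si](C)(C)C(C)(C)C | intermediate
5 | (2-methylallyl)magnesium chloride | CC(=C)C[Mg]Cl | starting material
6 | B-(2-methylallyl)diisopinocampheylborane, both isopinocampheyl groups derived from (+)-α-pinene | CC(=C)CB([C@H]1[C@H](C)[C@H]2C[C@@H](C1)C2(C)C)[C@H]1[C@H](C)[C@H]2C[C@@H](C1)C2(C)C | intermediate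
7 | O-diisopinocampheylboryl derivative (borinate) of carbinol 8 | CC(=C)C[C@H](OB([C@H]1[C@H](C)[C@H]2C[C@@H](C1)C2(C)C)[C@H]1[C@H](C)[C@H]2C[C@@H](C1)C2(C)C)c1cc(OCOC)c(Br)cc1O[Si](C)(C)C(C)(C)C | intermediate
8 | (S)-1-[4-bromo-2-(tert-butyldimethylsilyloxy)-5-(methoxymethoxy)phenyl]-3-methylbut-3-en-1-ol | CC(=C)C[C@H](O)c1cc(OCOC)c(Br)cc1O[Si](C)(C)C(C)(C)C | intermediate
9 | (S)-tert-butyl-[1-[4-bromo-2-(tert-butyldimethylsilyloxy)-5-(methoxymethoxy)phenyl]-3-methylbut-3-enyloxy]dimethylsilane | CC(=C)C[C@H](O[Si](C)(C)C(C)(C)C)c1cc(OCOC)c(Br)cc1O[Si](C)(C)C(C)(C)C | intermediate
10 | (S)-5-bromo-2-[1-(tert-butyldimethylsilyloxy)-3-methylbut-3-enyl]-4-(methoxymethoxy)phenol | CC(=C)C[C@H](O[Si](C)(C)C(C)(C)C)c1cc(OCOC)c(Br)cc1O | intermediate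
11 | but-3-en-2-one | CC(=O)C=C | starting material
12 | [7-bromo-4-(tert-butyldimethylsilyloxy)-6-(methoxymethoxy)-2-methylchroman-2-yl]methylpalladium trifluoroacetate, C2 and C4 arranged in space as in 13, bis(oxazoline) ligand on palladium not drawn | FC(F)(F)C(=O)O[Pd]C[C@]1(C)C[C@H](O[Si](C)(C)C(C)(C)C)c2cc(OCOC)c(Br)cc2O1 | intermediate
13 | (E)-5-[(2R,4S)-7-bromo-4-(tert-butyldimethylsilyloxy)-6-(methoxymethoxy)-2-methylchroman-2-yl]pent-3-en-2-one | CC(=O)/C=C/C[C@]1(C)C[C@H](O[Si](C)(C)C(C)(C)C)c2cc(OCOC)c(Br)cc2O1 | intermediate
14 | 5-[(2R,4S)-7-bromo-4-(tert-butyldimethylsilyloxy)-6-(methoxymethoxy)-2-methylchroman-2-yl]pentan-2-one | CC(=O)CCC[C@]1(C)C[C@H](O[Si](C)(C)C(C)(C)C)c2cc(OCOC)c(Br)cc2O1 | intermediate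
15 | 5-[(2R,4S)-7-bromo-4-(tert-butyldimethylsilyloxy)-6-(methoxymethoxy)-2-methylchroman-2-yl]-2-methylpentan-2-ol | CC(C)(O)CCC[C@]1(C)C[C@H](O[Si](C)(C)C(C)(C)C)c2cc(OCOC)c(Br)cc2O1 | intermediate
16 | (2R,4S)-7-bromo-2-(4-hydroxy-4-methylpentyl)-6-(methoxymethoxy)-2-methylchroman-4-ol | CC(C)(O)CCC[C@]1(C)C[C@H](O)c2cc(OCOC)c(Br)cc2O1 | intermediate
17 | (R)-7-bromo-2-(4-hydroxy-4-methylpentyl)-6-(methoxymethoxy)-2-methylchroman-4-one | CC(C)(O)CCC[C@]1(C)CC(=O)c2cc(OCOC)c(Br)cc2O1 | intermediate
18 | (R)-7-bromo-6-hydroxy-2-(4-hydroxy-4-methylpentyl)-2-methylchroman-4-one | CC(C)(O)CCC[C@]1(C)CC(=O)c2cc(O)c(Br)cc2O1 | target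

## Step count and least certain steps

Total step count: 12. Longest linear sequence: 12 steps (1 to 18); 5 and 11 are bought and enter in steps 4 and 7.

**Step 7 (key step).** The second half of the domino is the most likely point of failure. Oxypalladation is reversible and becomes productive only when alkylpalladium 12 is captured. That centre is neopentyl-like, the benzylic silyloxy group adds bulk on the same ring, and the enone competes for the metal. Slow insertion, protonolysis of the C–Pd bond by the acid liberated from the catalyst, and deposition of the metal are therefore the probable failure modes. Loss of facial selectivity through a mismatch between ligand and C4 is the second concern. It is buffered because the C2 epimer would be a diastereomer.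

Fallback, from 10 back to 13: the same catalyst and oxidant are used under CO (1 atm) in MeOH/CH2Cl2. CO insertion into 12 is fast, and methanolysis of the acylpalladium should give methyl 2-[(2S,4S)-7-bromo-4-(tert-butyldimethylsilyloxy)-6-(methoxymethoxy)-2-methylchroman-2-yl]acetate F1. This has the same spatial arrangement as 13; the C2 descriptor changes with the priorities. Reduction with i-Bu2AlH in CH2Cl2 at −78 °C gives 2-[(2S,4S)-7-bromo-4-(tert-butyldimethylsilyloxy)-6-(methoxymethoxy)-2-methylchroman-2-yl]acetaldehyde F2. Wittig olefination with the stabilised, non-basic ylide Ph3P=CHC(O)CH3 in toluene then forms the C2'=C3' bond and returns the route to 13.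

**Step 2.** Discrimination between the two phenols may be insufficient, leading to double alkylation or alkylation at the wrong oxygen. Both hydroxyls are acidified, one by the ortho formyl group and one by the ortho bromine, and the selectivity rests only on the hydrogen bond.

Fallback, from 2 back to 3: exhaustive alkylation with excess MOMCl and i-Pr2NEt gives 4-bromo-2,5-bis(methoxymethoxy)benzaldehyde F3. MgBr2·OEt2 in Et2O then removes only the acetal ortho to the formyl group, because magnesium is chelated between the carbonyl oxygen and that acetal oxygen. This returns the route to 3.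

**Step 9.** Deprotonation of the methyl ketone by the Grignard reagent may compete with addition, so that conversion stalls and 14 is returned on work-up.

Fallback, from 14 back to 15: methylenation with Ph3P=CH2 (from Ph3PCH3Br and KOt-Bu, THF) gives tert-butyl-[[(2R,4S)-7-bromo-6-(methoxymethoxy)-2-methyl-2-(4-methylpent-4-enyl)chroman-4-yl]oxy]dimethylsilane F4. Mukaiyama hydration (Co(acac)2 catalyst, PhSiH3, O2, i-PrOH) adds water in the Markovnikov sense to the 1,1-disubstituted alkene and returns the route to the tertiary alcohol 15. The aryl bromide and both protecting groups are inert to these conditions.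

**Step 12.** Prolonged exposure to protic acid may ionise the tertiary carbinol (elimination or chloride capture). It may also allow slow acid-catalysed opening and reclosure of ring B, which would erode the configuration at C2.

Fallback, from 17 directly to 18: the acetal is cleaved by thiolysis in place of hydrolysis, using ZnBr2 (1 equiv) and n-PrSH (2 equiv) in CH2Cl2 at 0 °C. The Lewis acid activates the acetal and the thiol takes over the methoxymethyl group within minutes, without a Brønsted acid strong enough to ionise the carbinol. This fallback makes no new compound (F0).

## Further compounds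

F1 | step 7 | methyl 2-[(2S,4S)-7-bromo-4-(tert-butyldimethylsilyloxy)-6-(methoxymethoxy)-2-methylchroman-2-yl]acetate | COC(=O)C[C@]1(C)C[C@H](O[Si](C)(C)C(C)(C)C)c2cc(OCOC)c(Br)cc2O1
F2 | step 7 | 2-[(2S,4S)-7-bromo-4-(tert-butyldimethylsilyloxy)-6-(methoxymethoxy)-2-methylchroman-2-yl]acetaldehyde | O=CC[C@]1(C)C[C@H](O[Si](C)(C)C(C)(C)C)c2cc(OCOC)c(Br)cc2O1
F3 | step 2 | 4-bromo-2,5-bis(methoxymethoxy)benzaldehyde | O=Cc1cc(OCOC)c(Br)cc1OCOC
F4 | step 9 | tert-butyl-[[(2R,4S)-7-bromo-6-(methoxymethoxy)-2-methyl-2-(4-methylpent-4-enyl)chroman-4-yl]oxy]dimethylsilane | CC(=C)CCC[C@]1(C)C[C@H](O[Si](C)(C)C(C)(C)C)c2cc(OCOC)c(Br)cc2O1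
F0 | step 12 | none | none
A1 | alternative 1 | (R)-6-(benzyloxy)-2-methyl-2-(4-methylpent-3-enyl)chroman-4-one | CC(C)=CCC[C@]1(C)CC(=O)c2cc(OCc3ccccc3)ccc2O1
A2 | alternative 1 | (R)-1-[5-(benzyloxy)-2-fluorophenyl]-3-hydroxy-3,7-dimethyloct-6-en-1-one | CC(C)=CCC[C@@](C)(O)CC(=O)c1cc(OCc2ccccc2)ccc1F
A3 | alternative 1 | (R)-linalool, (R)-3,7-dimethylocta-1,6-dien-3-ol | CC(C)=CCC[C@@](C)(O)C=C
A4 | alternative 2 | (R)-7-bromo-4,6-bis(tert-butyldimethylsilyloxy)-2-methyl-2-[4-methyl-4-(tert-butyldimethylsilyloxy)pentyl]-2H-chromene | CC(C)(O[Si](C)(C)C(C)(C)C)CCC[C@]1(C)C=C(O[Si](C)(C)C(C)(C)C)c2cc(O[Si](C)(C)C(C)(C)C)c(Br)cc2O1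
A5 | alternative 2 | tert-butyl-[1-[4-bromo-5-(tert-butyldimethylsilyloxy)-2-[(R)-7-(tert-butyldimethylsilyloxy)-3,7-dimethyloct-1-en-3-yl]oxyphenyl]ethenyloxy]dimethylsilane | C=C[C@@](C)(CCCC(C)(C)O[Si](C)(C)C(C)(C)C)Oc1cc(Br)c(O[Si](C)(C)C(C)(C)C)cc1C(=C)O[Si](C)(C)C(C)(C)C
A6 | alternative 3 | (R)-7-bromo-6-(tert-butyldimethylsilyloxy)-2-methyl-2-[4-methyl-4-(triethylsilyloxy)pentyl]chroman-4-one | CC(C)(O[Si](CC)(CC)CC)CCC[C@]1(C)CC(=O)c2cc(O[Si](C)(C)C(C)(C)C)c(Br)cc2O1
A7 | alternative 3 | 1-[4-bromo-5-(tert-butyldimethylsilyloxy)-2-[(R)-6-methyl-6-(triethylsilyloxy)heptan-2-yl]oxyphenyl]-2-diazoethanone | CC(C)(O[Si](CC)(CC)CC)CCC[C@@H](C)Oc1cc(Br)c(O[Si](C)(C)C(C)(C)C)cc1C(=O)C=[N+]=[N-]
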